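The depside is cut at the bond between the ester oxygen and C4 of ring B (the methoxy-pentyl benzoic acid ring, C1 bearing CO2H). C4 has hydrogens on both neighbours (C3, C5) and lies para to the C1 ester, whereas the ring A carbonyl carbon is wedged between C2–O and C6–pentyl. The key step therefore lets the ring A carboxylate oxygen act as nucleophile towards an aryl(2,4,6-trimethoxyphenyl)iodonium tosylate of ring B; ligand coupling at trivalent iodine forges O–C4 in one operation without touching the crowded carbonyl. The precursors are 2,4-bis(benzyloxy)-6-pentylbenzoic acid and the ring B iodonium salt carrying a benzyl ester; one hydrogenolysis then frees all three benzyl groups.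

Key step: step 8

Remark on the chemistry: the target has no stereocentre; compounds 1, 2, 7 and 10 are taken as purchasable, and in step 8 the acid is charged in slight excess over the base so that no free alkoxide meets the iodonium salt.

Step 1
Reactants: 1 4-bromo-2-methoxy-6-methylbenzoic acid; 2 1-iodobutane
Product: 4 4-bromo-2-methoxy-6-pentylbenzoic acid, via dilithio dianion 3 (not isolated)
Conditions: LiN(i-Pr)2 (2.1 equiv), THF, −78 °C; then 2 (1.2 equiv), −78 → 0 °C; aq. HCl
Reagents that add atoms: none
Why: Lateral lithiation, in which the second equivalent of the hindered amide base removes a benzylic proton ortho to the lithium carboxylate without halogen–lithium exchange at the aryl bromide, followed by SN2 alkylation of the benzylic carbanion by the primary iodide, should turn the methyl group into pentyl.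

Step 2
Reactants: 4 4-bromo-2-methoxy-6-pentylbenzoic acid
Product: 5 benzyl 4-bromo-2-methoxy-6-pentylbenzoate
Conditions: BnBr (1.2 equiv), K2CO3, DMF, rt → 40 °C
Reagents that add atoms: benzyl bromide BrCc1ccccc1
Why: SN2 alkylation of the carboxylate oxygen by benzyl bromide is insensitive to the two ortho substituents because the carbonyl carbon is not attacked.

Step 3
Reactants: 5 benzyl 4-bromo-2-methoxy-6-pentylbenzoate
Product: 6 benzyl 4-iodo-2-methoxy-6-pentylbenzoate
Conditions: CuI (5 mol %), NaI (2 equiv), trans-N,N'-dimethylcyclohexane-1,2-diamine (10 mol %), 1,4-dioxane, 110 °C, argon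
Reagents that add atoms: sodium iodide [Na+].[I-]
Why: The copper-catalysed aromatic Finkelstein reaction exchanges aryl bromide for iodide, driven by the low solubility of NaBr in dioxane, and the hindered ester should be inert under these neutral conditions.

Step 4
Reactants: 6 benzyl 4-iodo-2-methoxy-6-pentylbenzoate; 7 1,3,5-trimethoxybenzene
Product: 9 [4-(benzyloxycarbonyl)-3-methoxy-5-pentylphenyl](2,4,6-trimethoxyphenyl)iodonium tosylate, via hydroxy(tosyloxy)iodoarene 8 (not isolated)
Conditions: mCPBA (1.05 equiv), TsOH·H2O (1.05 equiv), MeCN, 77 °C; then 7 (1.05 equiv), 77 °C; Et2O trituration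
Reagents that add atoms: p-toluenesulfonic acid (used as the monohydrate) Cc1ccc(cc1)S(=O)(=O)O
Why: One-pot diaryliodonium synthesis, in which the peracid with TsOH oxidises the aryl iodide to trivalent iodine (8) and this electrophile then substitutes the very electron-rich trimethoxybenzene by electrophilic aromatic substitution, should give the unsymmetrical salt.

Step 5
Reactants: 10 olivetol (5-pentylbenzene-1,3-diol)
Product: 12 2,4-dihydroxy-6-pentylbenzaldehyde, via aryl iminium chloride 11 (not isolated)
Conditions: POCl3 (1.5 equiv), DMF, 0 °C → rt; then H2O, 50 °C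
Reagents that add atoms: N,N-dimethylformamide CN(C)C=O; water O
Why: Vilsmeier–Haack formylation of the resorcinol ring takes place at the carbon between the pentyl group and one hydroxyl (para to the other hydroxyl), the usual site for 5-alkylresorcinols, and aqueous hydrolysis of iminium 11 releases the aldehyde.

Step 6
Reactants: 12 2,4-dihydroxy-6-pentylbenzaldehyde
Product: 13 2,4-bis(benzyloxy)-6-pentylbenzaldehyde
Conditions: BnBr (2.4 equiv), K2CO3 (3 equiv), DMF, 60 °C
Reagents that add atoms: benzyl bromide BrCc1ccccc1
Why: Williamson ether synthesis on both phenoxides, with gentle heating for the hydroxyl that is hydrogen-bonded to the aldehyde, should give the bis-benzyl ether.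

Step 7
Reactants: 13 2,4-bis(benzyloxy)-6-pentylbenzaldehyde
Product: 14 2,4-bis(benzyloxy)-6-pentylbenzoic acid
Conditions: NaClO2, NaH2PO4, 2-methyl-2-butene, t-BuOH/THF/H2O, rt
Reagents that add atoms: sodium chlorite [Na+].[O-]Cl=O
Why: Pinnick oxidation converts the hindered aryl aldehyde into the acid under buffered conditions, with 2-methyl-2-butene trapping HOCl so that the electron-rich ring is not chlorinated.

Step 8
Reactants: 14 2,4-bis(benzyloxy)-6-pentylbenzoic acid; 9 [4-(benzyloxycarbonyl)-3-methoxy-5-pentylphenyl](2,4,6-trimethoxyphenyl)iodonium tosylate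
Product: 17 benzyl 4-{[2,4-bis(benzyloxy)-6-pentylbenzoyl]oxy}-2-methoxy-6-pentylbenzoate, via potassium carboxylate 15 (not isolated), via aryl(carboxylato)iodane 16 (not isolated)
Conditions: 14 (1.2 equiv), KOt-Bu (1.1 equiv), toluene, rt; then 9 (1.0 equiv), 110 °C
Reagents that add atoms: none
Why: Potassium carboxylate 15 replaces tosylate at trivalent iodine to give the T-shaped iodane 16, and reductive ligand coupling then joins the carboxylate oxygen to the ipso carbon C4 of ring B while 2-iodo-1,3,5-trimethoxybenzene departs. The closest known reaction type is the metal-free O-arylation of hindered benzoic acids with diaryliodonium salts under potassium tert-butoxide in toluene. No ring is closed and no stereocentre is formed. The step needs chemoselective transfer of the ring B aryl rather than the trimethoxyphenyl group; the para ester and the unsubstituted C3 and C5 positions of ring B, together with the electron-rich, doubly ortho-substituted dummy ligand that prefers to stay on iodine, should secure this. The crowded ring A carbonyl is never the electrophile, so the 2-benzyloxy and 6-pentyl groups do not hinder bond formation, and the absence of free alkoxide should suppress aryne formation and tert-butyl ether formation.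

Step 9
Reactants: 17 benzyl 4-{[2,4-bis(benzyloxy)-6-pentylbenzoyl]oxy}-2-methoxy-6-pentylbenzoate
Product: 18 4-[(2,4-dihydroxy-6-pentylbenzoyl)oxy]-2-methoxy-6-pentylbenzoic acid (target)
Conditions: H2 (1 atm), 10% Pd/C, EtOAc, rt
Reagents that add atoms: none
Why: Catalytic hydrogenolysis over Pd/C cleaves the three benzylic C–O bonds (two ethers, one ester) while the aryl ester link, the methyl ether and both arene rings should be inert.

Compound list
1 | 4-bromo-2-methoxy-6-methylbenzoic acid | Cc1cc(Br)cc(OC)c1C(=O)O | starting material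
2 | 1-iodobutane | CCCCI | starting material
3 | dilithio dianion of 1 (lithium 4-bromo-2-(lithiomethyl)-6-methoxybenzoate) | [Li+].[Li+].[CH2-]c1cc(Br)cc(OC)c1C(=O)[O-] | intermediate
4 | 4-bromo-2-methoxy-6-pentylbenzoic acid | CCCCCc1cc(Br)cc(OC)c1C(=O)O | intermediate
5 | benzyl 4-bromo-2-methoxy-6-pentylbenzoate | CCCCCc1cc(Br)cc(OC)c1C(=O)OCc1ccccc1 | intermediate
6 | benzyl 4-iodo-2-methoxy-6-pentylbenzoate | CCCCCc1cc(I)cc(OC)c1C(=O)OCc1ccccc1 | intermediate
7 | 1,3,5-trimethoxybenzene | COc1cc(OC)cc(OC)c1 | starting material
8 | benzyl 4-[hydroxy(tosyloxy)iodo]-2-methoxy-6-pentylbenzoate | CCCCCc1cc(I(O)OS(=O)(=O)c2ccc(C)cc2)cc(OC)c1C(=O)OCc1ccccc1 | intermediate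
9 | [4-(benzyloxycarbonyl)-3-methoxy-5-pentylphenyl](2,4,6-trimethoxyphenyl)iodonium tosylate | CCCCCc1cc([I+]c2c(OC)cc(OC)cc2OC)cc(OC)c1C(=O)OCc1ccccc1.Cc1ccc(cc1)S(=O)(=O)[O-] | intermediate
10 | olivetol (5-pentylbenzene-1,3-diol) | CCCCCc1cc(O)cc(O)c1 | starting material
11 | (2,4-dihydroxy-6-pentylbenzylidene)dimethyliminium chloride | CCCCCc1cc(O)cc(O)c1C=[N+](C)C.[Cl-] | intermediate
12 | 2,4-dihydroxy-6-pentylbenzaldehyde | CCCCCc1cc(O)cc(O)c1C=O | intermediate
13 | 2,4-bis(benzyloxy)-6-pentylbenzaldehyde | CCCCCc1cc(OCc2ccccc2)cc(OCc2ccccc2)c1C=O | intermediate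
14 | 2,4-bis(benzyloxy)-6-pentylbenzoic acid | CCCCCc1cc(OCc2ccccc2)cc(OCc2ccccc2)c1C(=O)O | intermediate
15 | potassium 2,4-bis(benzyloxy)-6-pentylbenzoate | CCCCCc1cc(OCc2ccccc2)cc(OCc2ccccc2)c1C(=O)[O-].[K+] | intermediate
16 | [4-(benzyloxycarbonyl)-3-methoxy-5-pentylphenyl][2,4-bis(benzyloxy)-6-pentylbenzoyloxy](2,4,6-trimethoxyphenyl)iodane (T-shaped, trivalent iodine) | CCCCCc1cc(OCc2ccccc2)cc(OCc2ccccc2)c1C(=O)OI(c1cc(CCCCC)c(C(=O)OCc2ccccc2)c(OC)c1)c1c(OC)cc(OC)cc1OC | intermediate
17 | benzyl 4-{[2,4-bis(benzyloxy)-6-pentylbenzoyl]oxy}-2-methoxy-6-pentylbenzoate | CCCCCc1cc(OCc2ccccc2)cc(OCc2ccccc2)c1C(=O)Oc1cc(CCCCC)c(C(=O)OCc2ccccc2)c(OC)c1 | intermediate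
18 | 4-[(2,4-dihydroxy-6-pentylbenzoyl)oxy]-2-methoxy-6-pentylbenzoic acid | CCCCCc1cc(O)cc(O)c1C(=O)Oc1cc(CCCCC)c(C(=O)O)c(OC)c1 | target

Total step count: 9. Longest linear sequence: 6 steps (steps 1, 2, 3, 4, 8, 9); steps 5 to 7 form the second branch.

Steps most likely to fail

Step 8. The ligand coupling may be outrun by thermal decomposition of the iodonium salt, by base-induced aryne formation, or by partial transfer of the wrong aryl group. The fallback makes the same ester by acyl activation; it sets out from bromide 5 and acid 14 and comes back at 17. Bromide 5 would undergo Miyaura borylation (B2pin2, KOAc, Pd(dppf)Cl2, dioxane, 90 °C) to benzyl 2-methoxy-6-pentyl-4-(4,4,5,5-tetramethyl-1,3,2-dioxaborolan-2-yl)benzoate F1. Oxidation (NaBO3·4H2O, THF/H2O, rt) would give benzyl 4-hydroxy-2-methoxy-6-pentylbenzoate F2. Acid 14 would then be activated with trifluoroacetic anhydride in toluene at rt as 2,4-bis(benzyloxy)-6-pentylbenzoic trifluoroacetic anhydride F3, an acylium-type activation that tolerates two ortho substituents, and F3 would acylate phenol F2 to give 17.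

Step 4. The peracid may over-oxidise the electron-rich ring B iodide, the trivalent iodine intermediate may arylate a second ring B molecule before trimethoxybenzene is added, or the lipophilic salt may fail to crystallise. The fallback avoids the iodonium salt and forms the same O–C4 bond by nickel-catalysed, photosensitised C–O coupling of an aryl bromide with a carboxylic acid. It sets out from bromide 5 and acid 14 and comes back at 17, replacing steps 3, 4 and 8 (NiBr2·glyme, 4,4'-di-tert-butyl-2,2'-bipyridine, Ir(ppy)3, N-tert-butylisopropylamine, DMF, blue light, rt). The para ester of 5 makes it a favourable bromide for this known coupling. This fallback makes no new compound (F0).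

Step 1. Deprotonation may occur on the ring next to bromine instead of at the methyl group, leading to benzyne-derived loss of material, or the alkylation may stop short or run on to double alkylation. The fallback reverses the polarity of the chain extension; it sets out from 1 and comes back at 4. Acid 1 would be esterified (MeI, K2CO3, DMF) to methyl 4-bromo-2-methoxy-6-methylbenzoate F4. Wohl–Ziegler bromination (NBS, AIBN, PhCF3, 80 °C) would give methyl 4-bromo-2-(bromomethyl)-6-methoxybenzoate F5. Substitution of the benzylic bromide with lithium dibutylcuprate (n-Bu2CuLi, THF, −78 °C) would give methyl 4-bromo-2-methoxy-6-pentylbenzoate F6. The hindered methyl ester would finally be cleaved at its methyl carbon (LiI, pyridine, reflux; aq. HCl) to return acid 4.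

Further compounds
F1 | step 8 | benzyl 2-methoxy-6-pentyl-4-(4,4,5,5-tetramethyl-1,3,2-dioxaborolan-2-yl)benzoate | CCCCCc1cc(B2OC(C)(C)C(C)(C)O2)cc(OC)c1C(=O)OCc1ccccc1
F2 | step 8 | benzyl 4-hydroxy-2-methoxy-6-pentylbenzoate | CCCCCc1cc(O)cc(OC)c1C(=O)OCc1ccccc1
F3 | step 8 | 2,4-bis(benzyloxy)-6-pentylbenzoic trifluoroacetic anhydride | CCCCCc1cc(OCc2ccccc2)cc(OCc2ccccc2)c1C(=O)OC(=O)C(F)(F)F
F0 | step 4 | none | none
F4 | step 1 | methyl 4-bromo-2-methoxy-6-methylbenzoate | Cc1cc(Br)cc(OC)c1C(=O)OC
F5 | step 1 | methyl 4-bromo-2-(bromomethyl)-6-methoxybenzoate | BrCc1cc(Br)cc(OC)c1C(=O)OC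
F6 | step 1 | methyl 4-bromo-2-methoxy-6-pentylbenzoate | CCCCCc1cc(Br)cc(OC)c1C(=O)OC
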